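Time is the budget in south-west: the dosing takes 0.800 h of the 1.0 h.

| flask | D | E | remark | time |
|---|---|---|---|---|
| Saturday's | 10 mM | 1 µM | run made earlier |  |
| Sunday's | 5 mM | 1 µM | run made earlier |  |
| Wednesday's | 7.5 mM | 1 µM | run made earlier |  |
| north | 10 mM | 1.0 µM | one stirred flow tank at steady state, fed with the mixture as stated, mean residence time 10.0 h |  |
| east | 10 mM | 1.0 µM | everything together in a closed stirred flask, run for 1.0 h | 1.0 h |
| south-west | 10 mM (fed, over 0.800 h) | 1.0 µM | a stirred flask in which D is dosed at a steady rate over 0.800 h without added volume, worked up at 1.0 h | 1.0 h |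
| south-east | 10 mM | 1.0 µM | a single well-mixed tank run continuously and read at steady state, 1.0 h in it on average |  |

- Saturday's (time / min: G / %): 3.00: 2.5; 10.0: 14.6; 15.0: 21.4; 25.0: 33.8; 40.0: 52.4; 50.0: 65.0; 60.0: 74.4
- Sunday's (time / min: G / %): 3.00: 9.1; 10.0: 24.1; 15.0: 32.8; 25.0: 53.9; 40.0: 72.5; 50.0: 82.5; 60.0: 89.6
- Wednesday's (time / min: G / %): 5.00: 9.7; 8.00: 15.5; 12.0: 23.2; 15.0: 27.5; 25.0: 43.1; 40.0: 63.0; 60.0: 82.3

(each reading ± 1 percentage point)

- the stated concentrations are those of everything mixed, before any reaction; amounts are the same in each set-up
- what was read earlier has a scatter of 1 percentage point, one standard deviation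
- reactions considered so far: E -> Z; D + E -> G + E
- the feed brings no volume worth counting
- the earlier runs were made in a closed, stirred flask

1. order of the set-ups by the amount of G at the outlet or at the end, in percent of the D put in, highest first (north / east / south-west / south-east)
2. amount of G at the outlet or at the end, in percent of the D put in, north
3. amount of G at the outlet or at the end, in percent of the D put in, east
4. amount of G at the outlet or at the end, in percent of the D put in, south-west
5. amount of G at the outlet or at the end, in percent of the D put in, south-east

Take Saturday's mean turnover over the hour, a reading with its scatter, as a working plateau rate (zero-order behaviour, in the trade's term): 7.44 mM h⁻¹. Sunday's readings show the pace lower at low D: 5.96 mM h⁻¹ around 3.05 mM of D, and 3.72 mM h⁻¹ around 1.84 mM, both slower than the plateau.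

South-west receives D at 12.5 mM h⁻¹. My reckoning guesses a rate during the feed, gets the D standing at the end of the feed, halves that for the mean D, reads a new rate at that mean, and goes round again. After the feed, I let the plateau rate remove 1.49 mM.

Reckoned ceiling, plateau rate throughout: 74.4% G, with 4.05 mM of D at the end of the feed and a mean of 2.02 mM.

Reckoned floor, Sunday's lower rate: 7.02 mM of D, so 44.6% G, with a mean of 3.51 mM.

Tighter ceiling, Sunday's higher rate: 5.23 mM of D, so 62.6% G, with a mean of 2.62 mM.

Last pass, rate interpolated at that mean: 5.16 mM h⁻¹, giving 5.87 mM of D and 56.1% G.

I commit to 56.1%, inside the bracket from 44.6% to 62.6%. The forecast, which says “dosing keeps D low”, gives 94% for north, 74% for east, 57% for south-west (inside my bracket) and 61% for south-east, in the order north > east > south-east > south-west.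

The flasks give 93.0% for north, 72.5% for east, 56.8% for south-west and 61.2% for south-east, in the order north > east > south-east > south-west.

    E → Z (k = 0.00200 min⁻¹)
    D + E → G + E, rate k2*[D]*[E]/(1 + ([D]/Km2) + ([D]/Ksi2)^2) (5.50 mM, 9.60 mM, k = 55000 L mol⁻¹ min⁻¹)

South-west lands at 56.8%, inside the bracket. The D in south-west peaks at 5.67 mM at 0.800 h. Taking the plateau's 1.49 mM from that peak leaves 4.18 mM, and at 1.00 h south-west holds 43% of its charge of D, which is 4.32 mM.

Now charge a flask like south-west with 40 mM of D. The plateau rate held over the hour gives 18.6% of that charge as G; the computed flask gives 15.8%, lower than that reckoning.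

The numbers in the tables were computed from invented constants, and the scatter is random.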